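## Remarks and assumptions

- Locants: chromone O1, C2–C4, C4a, C5–C8, C8a; furan oxygen between C2 and C2'; ring B C1'–C6' (C1' on C3); pyran B O1''(on C4')–C2''(Me2)–C3''–C4''(on C3'); pyran A O1'''(on C7)–C2'''(Me2)–C3'''=C4'''(on C8).
- The target diol is trans, (3''R,4''S).
- Assumption: compounds 1, 5, 10 and 12 are taken to be commercially available.
- The connectivity of the bis(propargyl ether) and of the bis(chromene) follows from the target and needs no correction. Three points of the simplest version of the plan are changed:
  - The 5-OH is carried as an acetate as well. O1, O7 and O5 are through-conjugated with the C4 carbonyl, not cross-conjugated, and remain donors toward C8. A free 5-OH para to C8 would therefore make the ring A olefin at least as reactive toward an electrophilic oxidant as the ring B olefin.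
  - The oxygen transfer uses an anhydrous low-temperature (salen)MnCl protocol. A buffered aqueous dioxirane would hydrolyse aryl acetates.
  - Ring A starts from 2,6-dimethoxytoluene. A 3,5-dioxygenated 4-methylbenzoic acid has its carboxyl on the ring carbon that must carry O1 and would need a carbon-to-oxygen exchange.

## Structural features

The target is a hexacyclic coumaronochromone: ring A, the 4-pyranone, the furan and ring B form a benzofuro[2,3-b]chromen-11-one, with one pyran on each benzene ring. Pyran A is a 2,2-dimethyl-2H-pyran fused angularly through O7 and C8; pyran B is a 2,2-dimethyl-3,4-dihydro-2H-pyran fused through O4' and C3'. Ring A is fully substituted (chelated 5-OH, 6-methyl, O7, C8, O1) and ring B keeps only H6' and a free 5'-OH next to the pyran oxygen. The only stereocentres are the adjacent carbinols C3'' and C4'' of pyran B, trans to each other. C4'' is benzylic and flanked by O2' and O4', so it ionises easily and is the centre that can epimerise; C3'' is a neopentyl carbinol. Fragile elements are this benzylic alcohol, the ring A chromene double bond (acid, oxidants), the ketene-acetal carbon C2 bonded to O1 and the furan oxygen (nucleophiles, strong base), and the oxidisable 5'-hydroxyl para to the furan oxygen. The real difficulties are the ring A regiochemistry (6-methyl and angular pyran), telling O4' from O5', and oxidising one of two very similar chromene double bonds with absolute control. The key step exploits the fact that each pyran oxygen has one unsubstituted ortho carbon only: O7 lies between C6 (methyl) and C8 (H), O4' between C5' (oxygen) and C3' (H).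

## Logic of the disconnections

24 to 22: the C4''–O bond of the benzylic carbinol and the two acetyl C–O bonds are cut. A trans-diol is the anti-hydrolysis product of a cis-fused oxirane, and C4'' is the benzylic, unhindered terminus. Two adjacent stereocentres become one stereochemical event. The forward step must open at C4'' with inversion and not through a free cation; the acetates fall in the same operation (23 is not isolated).

22 to 21: both C–O bonds of the oxirane are cut. The precursor is achiral, so all chirality comes from a catalyst acting on a cis-disubstituted 2,2-dimethylchromene olefin. The demand is double: facial control and preference for the ring B olefin over the ring A olefin, which is why 21 carries the 5-acetate.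

21 to 17: C8–C4''' and C3'–C4'' are cut and the two O–CMe2 bonds are traced to the ether bonds of 17. This removes two rings and four bonds in one operation and leaves a flat tetracyclic bis-ether. The forward step must send each sigmatropic shift to the single free ortho carbon and run both cascades to completion in one heating without losing the acetates.

17 to 16: the two acyl C–O bonds are cut. The acetates can only be placed after the core exists, because the 5'-hydroxyl is created by the annulation. The chelated 5-OH must be acylated as well.

16 to 11 and 14: C3–C1' and C2–O2' are cut. This is the convergent union of the two aromatic halves. The quinone level of 14 supplies the electrophile and, after addition, two hydroxyls: one closes the furan and the other is the future 5'-OH, so O4' and O5' are differentiated without protecting groups. The forward step needs attack at C5 of 14, closure at C2 and not at C4, and no redox scrambling.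

14 to 13 to 12 and 10: the two O–CH3 bonds para to each other are cut oxidatively, then the O–C bond of the tertiary propargyl ether. The demand is that the tertiary ether survives the oxidant.

11 to 9 and 10, and 9 to 8: the O7–C bond, then both O–CH3 bonds. Alkylation must take the 7-OH and leave the chelated 5-OH; demethylation must spare the aminochromone.

8 to 7, 7 to 4 and 5, 4 to 3, 3 to 1: O1–C2 (ring closure that keeps the amine), C2–C3 (acyl transfer to the ketone methyl), C4–C4a (acylation), and C–O at the carbon para to the methyl group. Because 3 is symmetric, the oxygen that becomes O1 is necessarily the one flanked by hydrogen, which fixes 6-methyl over 8-methyl. The demand is a C–H oxidation at the one sterically open position of 1.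

## Other disconnections considered

Alternative 1: Ring B is dismantled along C1'–C2', C2'–C3' and C5'–C6' into the alkenyl(benzyloxy)carbene complex A1 of zerovalent chromium, one of its CO ligands and the 3-ethynyl-2-morpholinochromone A2. A1 carries the chiral-pool dihydropyran with both silyl-protected carbinols. The forward step is a Dötz benzannulation (alkyne insertion, CO insertion, electrocyclisation, tautomerisation) to the 2-morpholinoisoflavone A3. Its free 2'-OH would then displace morpholine to close the furan.
- In favour: both stereocentres are in place before ring B exists, so neither asymmetric catalysis nor site selectivity is needed. On stereochemical security this plan is better than the chosen one. It differentiates O2' from O5' automatically, which equals what the quinone does in the chosen route.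
- Against: stoichiometric chromium; A1 is an α-oxygenated alkenyl carbene with an allylic silyloxy group, a class prone to cyclobutenone and furan side channels, and it needs a long preparation; A2 is a hindered push–pull alkyne. Three benzyl and two silyl ethers must be removed. Hydrogenolysis excludes a chromene, so pyran A must be added afterwards by selective 7-O-propargylation beside a free 5'-OH and a separate single cascade.
- Comparison: the benzannulation forms three C–C bonds and one ring; the chosen step forms four bonds and two rings, is metal-free and is a pure isomerisation. The alternative is clearly longer than the 13 steps of the chosen plan.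

Alternative 2: C3–C1' and C2–O2' are cut between two fully elaborated halves, the pyrano-fused 2-morpholinochromone A4 and the chiral chromanquinone diacetate A5. In acetic acid C3 of A4 would add to A5 and the hydroquinone hydroxyl would displace morpholine, giving the target diacetate A6; deacetylation finishes.
- In favour: the bond set and reaction type are those of step 9 of the chosen route, so it is equal in mechanism and in level of precedent. The asymmetric epoxidation is done on a simple mono-chromene, so the site-selectivity problem of step 12 disappears; on this point the alternative is better. It is the most convergent plan and about equal in step count.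
- Against: the least precedented reaction is moved to the penultimate step and must work on both advanced fragments. A5 has a benzylic acetoxy group next to a quinone carbonyl (enolisation to a quinone methide, loss of acetic acid, erosion at C4). Once ring B is aromatic and electron-rich, the C4'' acetate can ionise in acetic acid. The ring A chromene must survive the acid. Two separate cascades replace the double one.
- Comparison: the chosen plan puts the risky union early, on simple achiral partners, and keeps the stereocentres out of acid until the last step, at the price of the site-selectivity question.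

Alternative 3: The single carbon C2 is removed (O1–C2, C2–C3, C2–O2'), leading to the dihydroxydeoxybenzoin A7 and carbon disulfide. With NaH the enolate adds to carbon disulfide, the ring A phenoxide closes the pyranone, and after S-methylation the ring B phenol closes the furan with loss of methanethiol, giving A8.
- In favour: closure of coumaronochromones through 2-(methylsulfanyl)isoflavones is established chemistry, so on precedent for the core it is better than the chosen plan. The ring B stereocentres are pre-installed, so no site selectivity is needed.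
- Against: A7 is the hard compound. Assembling a 2,2'-dihydroxydeoxybenzoin from a chiral ring B partner needs Lewis-acid acylation beside a benzylic silyl ether, and 2'-hydroxydeoxybenzoins dehydrate readily to 2-arylbenzofurans. After A8, three benzyl ethers must be removed, pyran A appended by selective propargylation and a single cascade, and the silyl ethers cleaved.
- Comparison: five protecting groups and a single use of the cascade make it longer. The chosen plan needs no protecting group on ring B beyond the acetate and forms both pyrans at once, but depends on one unprecedented union and one site-selective oxidation.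

Key step: step 11

## Route

Step 1
Reactants: 1 2,6-dimethoxytoluene
Product: 3 3,5-dimethoxy-4-methylphenol, via aryl pinacol boronate 2 (not isolated)
Conditions: [Ir(OMe)(cod)]2 (cat., cod = 1,5-cyclooctadiene), 4,4'-di-tert-butyl-2,2'-bipyridine (cat.), B2pin2, THF, 80 °C; then KHSO5 (as 2KHSO5·KHSO4·K2SO4), acetone/H2O, 25 °C
Reagents that add atoms: bis(pinacolato)diboron, CC1(C)OB(OC1(C)C)B1OC(C)(C)C(C)(C)O1 (boryl group of 2 only); potassium peroxymonosulfate, [K+].[O-]S(=O)(=O)OO (phenol oxygen of 3)
Why: Iridium-catalysed C–H borylation is sterically controlled and should take the only C–H without an ortho substituent (para to the methyl group); oxidation of the boronate in the same pot gives the symmetric phenol (C–H borylation/oxidation).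

Step 2
Reactants: 3 3,5-dimethoxy-4-methylphenol
Product: 4 1-(6-hydroxy-2,4-dimethoxy-3-methylphenyl)ethan-1-one
Conditions: AcOH, BF3·OEt2, 85 °C; aq. NaOAc work-up
Reagents that add atoms: acetic acid, CC(=O)O
Why: Friedel–Crafts acylation ortho to the phenol; the two ortho positions are equivalent by symmetry and the para position is blocked by methyl, so one ketone only can form, and in it the free hydroxyl (future O1) is flanked by hydrogen.

Step 3
Reactants: 4 1-(6-hydroxy-2,4-dimethoxy-3-methylphenyl)ethan-1-one; 5 pyrrolidine-1-carbonyl chloride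
Product: 7 1-(6-hydroxy-2,4-dimethoxy-3-methylphenyl)-3-(pyrrolidin-1-yl)propane-1,3-dione, via aryl carbamate 6 (not isolated)
Conditions: NaH (1.1 equiv), THF, 0 °C, then 5; then NaH (2.5 equiv), reflux; aq. NH4Cl
Reagents that add atoms: none
Why: Carbamoyl Baker–Venkataraman rearrangement: the phenoxide is O-carbamoylated, then the ketone enolate attacks the carbamate carbonyl intramolecularly and the carbamoyl group moves from oxygen to carbon, giving the chelated β-ketoamide.

Step 4
Reactants: 7 1-(6-hydroxy-2,4-dimethoxy-3-methylphenyl)-3-(pyrrolidin-1-yl)propane-1,3-dione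
Product: 8 5,7-dimethoxy-6-methyl-2-(pyrrolidin-1-yl)-4H-chromen-4-one
Conditions: Tf2O, CH2Cl2, 0 → 25 °C; then MeOH, aq. NaHCO3
Reagents that add atoms: none
Why: Tf2O activates the amide oxygen as an O-triflyl iminium ion, the phenol adds and triflic acid is lost; this known cyclodehydration keeps the amine, whereas protic acid would expel it and give the 4-hydroxycoumarin.

Step 5
Reactants: 8 5,7-dimethoxy-6-methyl-2-(pyrrolidin-1-yl)-4H-chromen-4-one
Product: 9 5,7-dihydroxy-6-methyl-2-(pyrrolidin-1-yl)-4H-chromen-4-one
Conditions: BBr3, CH2Cl2, −78 → 25 °C; then MeOH, aq. NaHCO3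
Reagents that add atoms: none
Why: Lewis-acid cleavage of aryl methyl ethers; the 5-OMe should go first through chelation with the C4 carbonyl and the 7-OMe at 25 °C; pyrrolidine was chosen because, unlike morpholine, it has no ether bond that BBr3 could cleave.

Step 6
Reactants: 9 5,7-dihydroxy-6-methyl-2-(pyrrolidin-1-yl)-4H-chromen-4-one; 10 3-chloro-3-methylbut-1-yne
Product: 11 5-hydroxy-6-methyl-7-[(2-methylbut-3-yn-2-yl)oxy]-2-(pyrrolidin-1-yl)-4H-chromen-4-one
Conditions: K2CO3, KI (cat.), CuI (cat.), acetone, 60 °C
Reagents that add atoms: none
Why: Copper-catalysed O-alkylation of a phenol with a tertiary propargyl chloride; the 7-OH is the acidic, unchelated phenol, while the 5-OH is held in the hydrogen bond to C4=O and should stay free.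

Step 7
Reactants: 12 2,5-dimethoxyphenol; 10 3-chloro-3-methylbut-1-yne
Product: 13 1,4-dimethoxy-2-[(2-methylbut-3-yn-2-yl)oxy]benzene
Conditions: K2CO3, KI (cat.), CuI (cat.), acetone, 60 °C
Reagents that add atoms: none
Why: The same copper-catalysed O-propargylation on the only hydroxyl of 12.

Step 8
Reactants: 13 1,4-dimethoxy-2-[(2-methylbut-3-yn-2-yl)oxy]benzene
Product: 14 2-[(2-methylbut-3-yn-2-yl)oxy]cyclohexa-2,5-diene-1,4-dione
Conditions: (NH4)2Ce(NO3)6, MeCN/H2O, 0 °C
Reagents that add atoms: water, O
Why: Oxidative demethylation of a para-dimethoxyarene to the para-quinone; the two methoxy groups para to each other leave as methanol and the tertiary propargyl ether (a vinylogous ester in the product) is kept.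

Step 9
Reactants: 11 5-hydroxy-6-methyl-7-[(2-methylbut-3-yn-2-yl)oxy]-2-(pyrrolidin-1-yl)-4H-chromen-4-one; 14 2-[(2-methylbut-3-yn-2-yl)oxy]cyclohexa-2,5-diene-1,4-dione
Product: 16 5,5'-dihydroxy-6-methyl-7,4'-bis[(2-methylbut-3-yn-2-yl)oxy]coumaronochromone (1,9-dihydroxy-2-methyl-3,8-bis[(2-methylbut-3-yn-2-yl)oxy]-11H-benzofuro[2,3-b]chromen-11-one), via hydroquinone adduct 15 (not isolated)
Conditions: AcOH, Ar, 25 → 50 °C, slow addition of 14
Reagents that add atoms: none
Why: Proposed new method: the 2-aminochromone is a cyclic tertiary enaminone (ketene N,O-acetal) whose C3 should add to C5 of the 2-alkoxyquinone, the position β to the carbonyl that is not deactivated as a vinylogous ester; tautomerisation gives hydroquinone 15, whose 2'-OH adds to C2 of the O-protonated vinylogous carbamate and expels pyrrolidine, closing the furan without change of oxidation level, while the second hydroxyl emerges as the free 5'-OH beside the 4'-ether; closure at C2 and not at C4 is expected because C2 is the amidinium-like carbon at which 2-aminochromones exchange their amine for oxygen nucleophiles; the closest known reaction type is the Nenitzescu benzofuran synthesis from tertiary enaminones and para-quinones.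

Step 10
Reactants: 16 5,5'-dihydroxy-6-methyl-7,4'-bis[(2-methylbut-3-yn-2-yl)oxy]coumaronochromone
Product: 17 5,5'-diacetoxy-6-methyl-7,4'-bis[(2-methylbut-3-yn-2-yl)oxy]coumaronochromone (the 5,5'-di-O-acetate of 16)
Conditions: Ac2O, pyridine, DMAP (cat.), CH2Cl2, 25 → 40 °C
Reagents that add atoms: acetic anhydride, CC(=O)OC(C)=O
Why: Acylation of both phenols, with DMAP for the chelated 5-OH; the 5'-acetate blocks C5' and protects the oxidisable phenol, and the 5-acetate removes the strongest donor conjugated with C8 and so lowers the reactivity of the future ring A olefin.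

Step 11
Reactants: 17 5,5'-diacetoxy-6-methyl-7,4'-bis[(2-methylbut-3-yn-2-yl)oxy]coumaronochromone
Product: 21 bis(chromene) diacetate: 5,5'-diacetoxy-6-methylcoumaronochromone with a 2,2-dimethyl-2H-pyran fused at O7/C8 (pyran A) and a second one fused at O4'/C3' (pyran B), via bis(allenyl) dienone 18 (not isolated), via bis(ortho-allenylphenol) 19 (not isolated), via bis(ortho-quinone methide) 20 (not isolated)
Conditions: 1,2-dichlorobenzene (degassed), 180 °C, Ar
Reagents that add atoms: none
Why: Each aryl 1,1-dimethylpropargyl ether should undergo an aromatic propargyl Claisen ([3,3]) shift that breaks O–CMe2 and joins the terminal alkyne carbon to the free ortho carbon (C8 on ring A, C3' on ring B), giving allenyl cyclohexadienones (18); enolisation restores the arenes (19), a 1,5-hydrogen shift from O–H to the central allene carbon gives ortho-quinone methides (20), and a thermal oxa-6π electrocyclisation (O7 to C2''' and O4' to C2'') closes each 2,2-dimethyl-2H-pyran. The closest known reaction type is the thermal rearrangement of aryl 1,1-dimethylpropargyl ethers to 2,2-dimethyl-2H-chromenes, run here twice in one molecule on two electronically independent benzene rings. Both rings are thus closed by electrocyclisation, and no stereocentre is formed. The selectivity needed is regiochemical: a shift to C6 or C5' would give a dienone whose methyl- or acetoxy-bearing carbon cannot enolise and can only revert, so the C6 methyl and the C5' acetoxy group leave C8 and C3' as the only productive sites and exclude the linear pyran isomers. The acetates, the ketene-acetal C2 and the chromone carbonyl are spectators in neutral thermolysis; acetyl migration from O5' to the transient 4'-OH is reversible and is drained by the irreversible ring closure.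

Step 12
Reactants: 21 bis(chromene) diacetate
Product: 22 (3''R,4''R)-3'',4''-epoxide of 21 (oxirane on pyran B; pyran A olefin intact)
Conditions: chloro[(R,R)-N,N'-bis(3,5-di-tert-butylsalicylidene)-1,2-cyclohexanediaminato]manganese, (R,R)-(salen)MnCl (5 mol%), mCPBA, N-methylmorpholine N-oxide, CH2Cl2, −78 °C
Reagents that add atoms: mCPBA (3-chloroperoxybenzoic acid), OOC(=O)c1cccc(Cl)c1
Why: Jacobsen–Katsuki epoxidation; cis-disubstituted 2,2-dimethylchromenes are the best substrates for this oxo transfer and the (R,R)-catalyst delivers oxygen to the face that gives the (3R,4R)-oxirane, so C3'' and C4'' are both set by the catalyst on an achiral substrate; the ring B olefin should react first because its benzylic carbon is flanked by the unattenuated ether oxygen O4', whereas the ring A olefin sits on the acyl-bearing ring whose oxygens (O1 and O7 as vinylogous esters, 5-OAc) are poor donors; the anhydrous low-temperature protocol spares the acetates and the acid-labile oxirane.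

Step 13
Reactants: 22 (3''R,4''R)-3'',4''-epoxide of 21
Product: 24 target CNP0351839.1 (trans-(3''R,4''S)-3'',4''-diol with free 5-OH and 5'-OH), via trans-diol diacetate 23 (not isolated)
Conditions: HClO4 (cat.), THF/H2O, 0 °C; then K2CO3 (0.5 equiv), MeOH, 0 °C; aq. NH4Cl
Reagents that add atoms: water, O
Why: Acid-catalysed hydrolysis of the oxirane; water should attack the benzylic C4'' (C3'' is neopentyl) with inversion, turning (3''R,4''R) into the trans-(3''R,4''S)-diol while C3'' keeps its oxygen and configuration; carbonate methanolysis then removes both aryl acetates without touching the diol, the chromene or the ketene-acetal C2, and any 5-acetate lost in the acid stage converges on the same product.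

## Compound list

1 | 2,6-dimethoxytoluene | COc1cccc(OC)c1C | starting material
2 | 2-(3,5-dimethoxy-4-methylphenyl)-4,4,5,5-tetramethyl-1,3,2-dioxaborolane | COc1cc(B2OC(C)(C)C(C)(C)O2)cc(OC)c1C | intermediate (not isolated)
3 | 3,5-dimethoxy-4-methylphenol | COc1cc(O)cc(OC)c1C | intermediate
4 | 1-(6-hydroxy-2,4-dimethoxy-3-methylphenyl)ethan-1-one | CC(=O)c1c(O)cc(OC)c(C)c1OC | intermediate
5 | pyrrolidine-1-carbonyl chloride | O=C(Cl)N1CCCC1 | starting material
6 | 2-acetyl-3,5-dimethoxy-4-methylphenyl pyrrolidine-1-carboxylate | CC(=O)c1c(OC(=O)N2CCCC2)cc(OC)c(C)c1OC | intermediate (not isolated)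
7 | 1-(6-hydroxy-2,4-dimethoxy-3-methylphenyl)-3-(pyrrolidin-1-yl)propane-1,3-dione | COc1cc(O)c(C(=O)CC(=O)N2CCCC2)c(OC)c1C | intermediate
8 | 5,7-dimethoxy-6-methyl-2-(pyrrolidin-1-yl)-4H-chromen-4-one | Cc1c(OC)cc2oc(N3CCCC3)cc(=O)c2c1OC | intermediate
9 | 5,7-dihydroxy-6-methyl-2-(pyrrolidin-1-yl)-4H-chromen-4-one | Cc1c(O)cc2oc(N3CCCC3)cc(=O)c2c1O | intermediate
10 | 3-chloro-3-methylbut-1-yne | C#CC(C)(C)Cl | starting material
11 | 5-hydroxy-6-methyl-7-[(2-methylbut-3-yn-2-yl)oxy]-2-(pyrrolidin-1-yl)-4H-chromen-4-one | Cc1c(OC(C)(C)C#C)cc2oc(N3CCCC3)cc(=O)c2c1O | intermediate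
12 | 2,5-dimethoxyphenol | COc1ccc(OC)c(O)c1 | starting material
13 | 1,4-dimethoxy-2-[(2-methylbut-3-yn-2-yl)oxy]benzene | COc1ccc(OC)c(OC(C)(C)C#C)c1 | intermediate
14 | 2-[(2-methylbut-3-yn-2-yl)oxy]cyclohexa-2,5-diene-1,4-dione | O=C1C=CC(=O)C(OC(C)(C)C#C)=C1 | intermediate
15 | 3-{2,5-dihydroxy-4-[(2-methylbut-3-yn-2-yl)oxy]phenyl}-5-hydroxy-6-methyl-7-[(2-methylbut-3-yn-2-yl)oxy]-2-(pyrrolidin-1-yl)-4H-chromen-4-one | Cc1c(OC(C)(C)C#C)cc2oc(N3CCCC3)c(-c3cc(O)c(OC(C)(C)C#C)cc3O)c(=O)c2c1O | intermediate (not isolated)
16 | 5,5'-dihydroxy-6-methyl-7,4'-bis[(2-methylbut-3-yn-2-yl)oxy]coumaronochromone | Cc1c(OC(C)(C)C#C)cc2oc3oc4cc(OC(C)(C)C#C)c(O)cc4c3c(=O)c2c1O | intermediate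
17 | 5,5'-diacetoxy-6-methyl-7,4'-bis[(2-methylbut-3-yn-2-yl)oxy]coumaronochromone (key-step precursor) | Cc1c(OC(C)(C)C#C)cc2oc3oc4cc(OC(C)(C)C#C)c(OC(C)=O)cc4c3c(=O)c2c1OC(C)=O | intermediate
18 | bis(allenyl) dienone: 7,4'-dioxo tautomer with 3-methylbuta-1,2-dienyl groups on sp3 C8 and C3' (configuration there not defined) | CC1=C(OC(C)=O)C2=C(OC3=C(C2=O)C2=C(O3)C(C=C=C(C)C)C(=O)C(OC(C)=O)=C2)C(C=C=C(C)C)C1=O | intermediate (not isolated)
19 | 5,5'-diacetoxy-7,4'-dihydroxy-6-methyl-8,3'-bis(3-methylbuta-1,2-dienyl)coumaronochromone | Cc1c(O)c(C=C=C(C)C)c2oc3oc4c(C=C=C(C)C)c(O)c(OC(C)=O)cc4c3c(=O)c2c1OC(C)=O | intermediate (not isolated)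
20 | bis(ortho-quinone methide): 7,4'-dioxo-8,3'-bis(3-methylbut-2-enylidene) tautomer | CC1=C(OC(C)=O)C2=C(OC3=C(C2=O)C2=C(O3)C(=CC=C(C)C)C(=O)C(OC(C)=O)=C2)C(=CC=C(C)C)C1=O | intermediate (not isolated)
21 | bis(chromene) diacetate (key-step product; pyran A at O7/C8, pyran B at O4'/C3', 5-OAc, 5'-OAc) | Cc1c2c(c3oc4oc5c6c(c(OC(C)=O)cc5c4c(=O)c3c1OC(C)=O)OC(C)(C)C=C6)C=CC(C)(C)O2 | intermediate
22 | (3''R,4''R)-3'',4''-epoxide of 21 | Cc1c2c(c3oc4oc5c6c(c(OC(C)=O)cc5c4c(=O)c3c1OC(C)=O)OC(C)(C)[C@@H]7O[C@H]67)C=CC(C)(C)O2 | intermediate
23 | (3''R,4''S)-3'',4''-dihydroxy-3'',4''-dihydro derivative of 21 (trans-diol, 5,5'-diacetate) | Cc1c2c(c3oc4oc5c6c(c(OC(C)=O)cc5c4c(=O)c3c1OC(C)=O)OC(C)(C)[C@H](O)[C@H]6O)C=CC(C)(C)O2 | intermediate (not isolated)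
24 | CNP0351839.1 | Cc1c2c(c3oc4oc5c6c(c(O)cc5c4c(=O)c3c1O)OC(C)(C)[C@H](O)[C@H]6O)C=CC(C)(C)O2 | target

## Step count and least certain steps

Total: 13 steps. Longest linear sequence: 11 steps (steps 1–6 and 9–13); the ring B branch is steps 7 and 8.

Step 9 (Proposed new method).
- What may go wrong: conjugate addition to the deactivated 2-alkoxyquinone may be slow or may occur at C6 of 14, which would place the ether on C3'. Hydroquinone 15 may be drained by redox exchange with unreacted 14. Closure could compete at C4.
- Fallback (known chemistry), from 11 and 13, back at 15 and then 16: the C3–C1' bond is made by cross-coupling.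
  - Iodination of 11 with N-iodosuccinimide (MeCN, 0 °C) gives the 3-iodo-2-aminochromone F1.
  - Bromination of 13 with N-bromosuccinimide, para to the propargyl ether, gives the aryl bromide F2.
  - Miyaura borylation (PdCl2(dppf), B2pin2, KOAc, dioxane, 80 °C) gives the pinacol boronate F3.
  - Suzuki–Miyaura coupling of F1 with F3 (PdCl2(dppf), K3PO4, dioxane/H2O, 70 °C) gives the 2',5'-dimethoxy-2-aminoisoflavone F4.
  - (NH4)2Ce(NO3)6 gives the quinone F5, and Na2S2O4 reduces it to 15, now isolated.
  - 15 is closed in AcOH at 50 °C by the acid-mediated addition–elimination at C2 that is familiar from the solvolysis of 2-aminochromones, giving 16.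

Step 11 (key step).
- What may go wrong: unequal rates of the two cascades. The ring A ether, on the acyl-deactivated ring and next to the methyl group, should be the slower one, so the first-formed chromene and the acetates are exposed to prolonged heating. Acetyl migration to the transient 4'-OH may park material, and allenyl intermediates may oligomerise.
- Fallback, from 17 back at 21, no new compound: a different mechanism. π-Acid-catalysed 6-endo hydroarylation of both alkynes with Ph3PAuNTf2 (CH2Cl2, 25 °C) forms C8–C and C3'–C directly, leaves the O–CMe2 bonds in place and involves no free phenol. The regiochemistry rests on the same blocking groups.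

Step 12.
- What may go wrong: insufficient discrimination between the two chromene olefins (oxygen transfer to ring A or to both), or erosion of enantioselectivity by uncatalysed peracid oxidation. The sense of induction rests on analogy with simple 2,2-dimethylchromenes.
- Fallback, from 11 and 13, back at 24: the ring B chromene is made and oxidised before the halves are joined; this gives up the double cascade.
  - Heating 11 (1,2-dichlorobenzene, 180 °C) gives the pyrano-fused aminochromone F6.
  - Heating 13 in the same way gives 5,8-dimethoxy-2,2-dimethyl-2H-chromene F7.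
  - The (R,R)-(salen)MnCl epoxidation of this single olefin gives the (3R,4R)-epoxide F8, and dilute aqueous acid gives the trans-diol F9.
  - (NH4)2Ce(NO3)6 gives the chromanquinone diol F10.
  - F6 and F10 are joined in AcOH at 25 °C by the step 9 annulation, which by then would be established, giving 24 directly.

Step 13.
- What may go wrong: loss of stereochemical fidelity at C4''. Ionisation of the oxirane to the benzylic cation, stabilised by O2' and O4', lets water add from both faces; a hydride shift to the chroman-3-one is also possible.
- Fallback, from 23 back at 23: stereo-correction by oxidation and reduction.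
  - The sequence is stopped after the acid stage and 23 is isolated as a C4'' epimer mixture.
  - MnO2 (CH2Cl2, 25 °C) oxidises the benzylic hydroxyl to the 3''-hydroxy-4''-ketone F11, leaving C3'' untouched.
  - NaBH4 (THF/MeOH, −40 °C) reduces it. Hydride is expected to approach anti to the pseudo-axial C2'' methyl group, which places the new hydroxyl trans to the C3'' hydroxyl and returns 23.
  - Methanolysis as in step 13 then gives 24.

## Further compounds

F1 | step 9 | 5-hydroxy-3-iodo-6-methyl-7-[(2-methylbut-3-yn-2-yl)oxy]-2-(pyrrolidin-1-yl)-4H-chromen-4-one | Cc1c(OC(C)(C)C#C)cc2oc(N3CCCC3)c(I)c(=O)c2c1O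
F2 | step 9 | 1-bromo-2,5-dimethoxy-4-[(2-methylbut-3-yn-2-yl)oxy]benzene | COc1c(Br)cc(OC)c(OC(C)(C)C#C)c1
F3 | step 9 | 2-{2,5-dimethoxy-4-[(2-methylbut-3-yn-2-yl)oxy]phenyl}-4,4,5,5-tetramethyl-1,3,2-dioxaborolane | COc1c(B2OC(C)(C)C(C)(C)O2)cc(OC)c(OC(C)(C)C#C)c1
F4 | step 9 | 3-{2,5-dimethoxy-4-[(2-methylbut-3-yn-2-yl)oxy]phenyl}-5-hydroxy-6-methyl-7-[(2-methylbut-3-yn-2-yl)oxy]-2-(pyrrolidin-1-yl)-4H-chromen-4-one | Cc1c(OC(C)(C)C#C)cc2oc(N3CCCC3)c(-c3cc(OC)c(OC(C)(C)C#C)cc3OC)c(=O)c2c1O
F5 | step 9 | 2-{5-hydroxy-6-methyl-7-[(2-methylbut-3-yn-2-yl)oxy]-4-oxo-2-(pyrrolidin-1-yl)-4H-chromen-3-yl}-5-[(2-methylbut-3-yn-2-yl)oxy]cyclohexa-2,5-diene-1,4-dione | Cc1c(OC(C)(C)C#C)cc2oc(N3CCCC3)c(C3=CC(=O)C(OC(C)(C)C#C)=CC3=O)c(=O)c2c1O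
F0 | step 11 | none | none
F6 | step 12 | 5-hydroxy-6,8,8-trimethyl-2-(pyrrolidin-1-yl)-4H,8H-pyrano[2,3-f]chromen-4-one | Cc1c2c(c3oc(N4CCCC4)cc(=O)c3c1O)C=CC(C)(C)O2
F7 | step 12 | 5,8-dimethoxy-2,2-dimethyl-2H-chromene | COc1ccc(OC)c2c1C=CC(C)(C)O2
F8 | step 12 | (3R,4R)-3,4-epoxy-5,8-dimethoxy-2,2-dimethyl-3,4-dihydro-2H-chromene | COc1c2c(c(OC)cc1)OC(C)(C)[C@@H]3O[C@H]23
F9 | step 12 | (3R,4S)-5,8-dimethoxy-2,2-dimethyl-3,4-dihydro-2H-chromene-3,4-diol | COc1c2c(c(OC)cc1)OC(C)(C)[C@H](O)[C@H]2O
F10 | step 12 | (3R,4S)-3,4-dihydroxy-2,2-dimethyl-3,4-dihydro-2H-chromene-5,8-dione | O=C1C=CC(=O)C2=C1OC(C)(C)[C@H](O)[C@H]2O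
F11 | step 13 | (3''S)-3''-hydroxy-4''-oxo analogue of 23 (same spatial arrangement at C3'' as in 23) | Cc1c2c(c3oc4oc5c6c(c(OC(C)=O)cc5c4c(=O)c3c1OC(C)=O)OC(C)(C)[C@H](O)C6=O)C=CC(C)(C)O2
A1 | alternative 1 | pentacarbonyl{(benzyloxy)[(3R,4S)-3,4-bis(tert-butyldimethylsilyloxy)-2,2-dimethyl-3,4-dihydro-2H-pyran-6-yl]methylidene}chromium | O=C=[Cr](=C=O)(=C=O)(=C=O)(=C=O)=C(OCc1ccccc1)C1=C[C@H](O[Si](C)(C)C(C)(C)C)[C@@H](O[Si](C)(C)C(C)(C)C)C(C)(C)O1
A2 | alternative 1 | 5,7-bis(benzyloxy)-3-ethynyl-6-methyl-2-(morpholin-4-yl)-4H-chromen-4-one | Cc1c(OCc2ccccc2)cc2oc(N3CCOCC3)c(C#C)c(=O)c2c1OCc1ccccc1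
A3 | alternative 1 | 2-morpholinoisoflavone with free 2'-OH, 5,7,5'-tribenzyl ether and (3''R,4''S)-bis-silylated pyran B diol | Cc1c(OCc2ccccc2)cc2oc(N3CCOCC3)c(-c3c(O)c4c(c(OCc5ccccc5)c3)OC(C)(C)[C@H](O[Si](C)(C)C(C)(C)C)[C@H]4O[Si](C)(C)C(C)(C)C)c(=O)c2c1OCc1ccccc1
A4 | alternative 2 | 5-hydroxy-6,8,8-trimethyl-2-(morpholin-4-yl)-4H,8H-pyrano[2,3-f]chromen-4-one | Cc1c2c(c3oc(N4CCOCC4)cc(=O)c3c1O)C=CC(C)(C)O2
A5 | alternative 2 | (3R,4S)-2,2-dimethyl-5,8-dioxo-3,4,5,8-tetrahydro-2H-chromene-3,4-diyl diacetate | O=C1C=CC(=O)C2=C1OC(C)(C)[C@H](OC(C)=O)[C@H]2OC(C)=O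
A6 | alternative 2 | 3'',4''-di-O-acetate of the target | Cc1c2c(c3oc4oc5c6c(c(O)cc5c4c(=O)c3c1O)OC(C)(C)[C@H](OC(C)=O)[C@H]6OC(C)=O)C=CC(C)(C)O2
A7 | alternative 3 | 1-[2,4-bis(benzyloxy)-6-hydroxy-3-methylphenyl]-2-[(3R,4S)-8-(benzyloxy)-3,4-bis(tert-butyldimethylsilyloxy)-5-hydroxy-2,2-dimethyl-3,4-dihydro-2H-chromen-6-yl]ethan-1-one | Cc1c(OCc2ccccc2)cc(O)c(C(=O)Cc2cc(OCc3ccccc3)c3c(c2O)[C@H](O[Si](C)(C)C(C)(C)C)[C@@H](O[Si](C)(C)C(C)(C)C)C(C)(C)O3)c1OCc1ccccc1
A8 | alternative 3 | coumaronochromone core, 5,7,5'-tribenzyl ether, (3''R,4''S)-bis-silyl ether, without pyran A | Cc1c(OCc2ccccc2)cc2oc3oc4c5c(c(OCc6ccccc6)cc4c3c(=O)c2c1OCc1ccccc1)OC(C)(C)[C@H](O[Si](C)(C)C(C)(C)C)[C@H]5O[Si](C)(C)C(C)(C)C
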